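The numbers of this flask were chosen freely; the flask was simulated.

**Early hours.** From the first hours the side step goes as the square of c(starting material), charged at 0.30 M. The quick number wanted is how much self-condensation product each flask ends with. Your hunch leans on how the second substrate goes in, but temperature comes first on the reckoning below.

the same everywhere: starting material 0.30 M; reagent 0.700 equiv; catalyst 4.2 mol%; time 12 h
- ash: second substrate 0.500 equiv (in portions, 4, over 8.0 h); temperature 25 °C; first portion at the start, last at 8.0 h
- larch: second substrate 0.500 equiv; temperature 25 °C; everything together at the start
- elm: second substrate 0.500 equiv (fed, over 8.0 h); the addition at −15 °C, then warmed to 25 °C; the feed brings no volume worth counting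
- cedar: second substrate 0.500 equiv (fed, over 8.0 h); temperature 25 °C; all else is in the flask from the start; the feed brings no volume worth counting

* the flask that comes out highest in amount of self-condensation product, in percent of the starting material charged; "all alike" if 1.5 percentage points covers them all (ash / larch / elm / cedar / all alike)
* amount of self-condensation product at the end, in percent of the starting material charged, ash
* amount of self-condensation product at the end, in percent of the starting material charged, larch
* amount of self-condensation product at the end, in percent of the starting material charged, elm
* amount of self-condensation product at the end, in percent of the starting material charged, cedar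

- a species is counted by the starting material in it: one self-condensation product counts as two
- a doubled species enters its step squared and goes two at a time
- all constants are for 25 °C and move with temperature by the activation energies and enthalpies

    second substrate + reagent + catalyst → catalyst + second product (k1 = 53.3 /M²/h, Ea1 = 48.0 kJ/mol)
    2 starting material → self-condensation product (k2 = 0.213 /M/h, Ea2 = 85.0 kJ/mol)
    starting material + reagent + catalyst ⇌ catalyst + target (K3 = 3.0 /M, k3 = 90.1 /M²/h, Ea3 = 48.0 kJ/mol, ΔH3 = −29.0 kJ/mol)
    (constants at 25 °C)

**Warm hours.** Two starting material go at each turn, so at 0.30 M the first half-life by self-condensation is 7.82 h. Left to itself, that step turns a share t/(t+τ) of the charge in time t, with τ this half-life.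

At −15 °C its constant shrinks by the factor 0.00493, so the half-life there is 1590 h, far longer than the 8.0 h of the cold feed. Elm's warm hours come to 4.04 h, the time at 25 °C plus the cold time multiplied by that factor.

Larch, ash and cedar each have 12 h of warm hours, so this clock gives them one share, 60.5 %, and cannot part them. Elm gets 34.0 %.

These are ceilings, not estimates. The pseudo-first-order half-life of starting material by the forward reversible step, reckoned for larch at its charge, is 2.9 h, shorter than 7.82 h, so starting material is drawn into target and c(starting material) falls faster than the clock assumes.

**The forecast.** It names larch highest: larch 47.8 % (45 % to 50.5 %), ash 43.5 % (40 % to 47 %), cedar 43 % (39.5 % to 46.5 %), elm 24 % (21.5 % to 26.5 %). For elm its ground is “leaving only about 4 h at 25 °C for the side reaction”. These figures differ from the reckoning above, standing lower: elm's 24 % is less than the ceiling of 34.0 %, and larch's 47.8 % is less than 60.5 %.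

**The simulation.** Larch comes out highest at 47.6 %, then ash at 45.9 %, cedar at 45.8 % and elm at 24.1 %. Each forecast value held within its tolerance.

**Clock tested.** Elm holds 0.459 % of self-condensation product at 8.00 h, when the cold feed ends, and 24.1 % at 12.0 h, so its 4.04 h of warm hours stand against larch's 12 h and 24.1 % against 47.6 %. The same elm flask left until 20 h has 12.0 h of warm hours, about what larch has, and it reads 47.2 %, beside larch's 47.6 %.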